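## Analysis of the target

The target is an ent-labdane, (1S,4aS,5R,8R,8aS)-8-acetoxy-1,4a-dimethyl-6-methylidene-5-[(2E)-3-methylpenta-2,4-dien-1-yl]decahydronaphthalene-1-carboxylic acid, a trans-fused decalin (ring A = C1–C5 and C10, ring B = C5–C10) with the C18 acid and C19 methyl on C4, an acetoxy group on C6, the exocyclic methylene C17 on C8, the diene chain C11–C16 on C9 and the C20 methyl on C10. The five stereocentres are (4S,5S,6R,9R,10S) in this numbering: the C19 and C20 methyls are both axial and syn, H5 is axial and anti to them, and C18, O6 and C11 are all equatorial, with O6 peri to C18 and H9 anti to C20. The sensitive groups are the conjugated diene (acid, electrophilic oxidants, radicals), the exocyclic alkene (acid-promoted migration into the ring) and the 6-acetoxy/18-acid pair, whose O-deacylated form is a γ-hydroxy acid set up to lactonise. The synthesis is hard because two quaternary carbons (C4, C10) flank C5, C6 carries oxygen at an unactivated position, C9 is a stereocentre next to quaternary C10, and the compound belongs to the enantiomeric series that the usual terpene pool does not give directly. The plan rests on the local symmetry of ring A: C4 and C10 each bear an axial methyl and an equatorial carbon (C18 on C4, C9 on C10) and flank the same methine C5. Ring A of dehydroabietic acid has exactly this pattern and can be read with C4 and C10 interchanged, so that its carboxyl carbon becomes C9 and the arene carbon on its C10 becomes C18, and this reading gives the ent series. The absolute configuration then depends only on keeping C9 and C18 chemically distinct until ring B is closed.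

## Retrosynthetic reasoning

**C18 oxidation level and the C6 acetate.** Target 31 is taken back through aldehyde 30 and alcohol 29 to silyl ether 28, its free alcohol 27 and diol 26. C18 is kept at the alcohol level until O6 is acetylated, because a free 6-hydroxy-18-acid would close back to the lactone. The forward steps must tell the primary C18 hydroxyl from the hindered secondary C6 hydroxyl and oxidise C18 without touching the diene.

**Side chain, C14=C15 and C12=C13.** Diene 26 is cut at C14=C15 to enal 24 and phosphonium salt 25 (Wittig methylenation). Enal 24 is cut at C12=C13 to allyl compound 22 and methacrolein 23 by cross-metathesis. This sets the E-trisubstituted alkene under thermodynamic control, needs no acid, and leaves the hindered exocyclic alkene alone.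

**C9–H and the exocyclic methylene.** Diol 22 comes from allylic alcohol 19 by reductive 1,3-transposition through hydrazide 20 and diazene 21. The C17–O bond is exchanged for C9–H and the alkene moves from C8=C9 to C8=C17. The forward step must deliver hydrogen to C9 on the face anti to C20.

**C9–C11 bond.** Triol 19 arises by reduction of ester lactone 18, which is cut at C9–C11 to enol triflate 16 and allyltributylstannane 17. A vinyl triflate at C9 is the natural product of a β-keto ester, and an allyl group brings C11 and C12 at the right oxidation level for the metathesis.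

**C6–O bond.** Lactone 16 is traced to primary amide 13 through N-iodoamide 14 and iminolactone 15. Equatorial C18 can reach only the equatorial hydrogen on C6 by 1,5-hydrogen transfer, so the acid itself directs the oxidation of the one unactivated position that needs oxygen. Amide 13 comes from keto ester amide 12 and this, through acid chloride 11, from acid 10. The enol triflate is made before the photolysis so that no enolisable β-keto ester meets electrophilic iodine.

**C8–C9 bond (key disconnection).** β-Keto ester 10 is opened at C8–C9 to seco diester acid 9. The cut is placed here because it turns ring B into two arms on an intact ring A that already holds C4, C5 and C10. The forward Dieckmann condensation must attack the C9 ester and leave C18 alone.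

**C7–C8 bond (one-carbon homologation).** Compound 9 is the Arndt–Eistert homologue of diacid 4: ketene 8 from diazoketone 7, which comes from 4 and (trimethylsilyl)diazomethane 2 through acid chlorides 5 and 6. The inserted carbon becomes C8, the old side-chain carboxyl carbon becomes C17.

**Arene degradation.** Diacid 4 is what remains of methyl ester 3 when the aromatic ring is oxidised away, and 3 is the methyl ester of dehydroabietic acid 1, made with 2. The ester made first marks C9; the acid unveiled from the arene is C18.

## Alternatives that were turned down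

**Alternative 1:** Ring A is cut at C3–C4 and C5–C10, with ring B closing through the C6–C9 tether in the same event. In the forward step the acyclic tetraene A2 undergoes an intramolecular Diels–Alder reaction, on heating or with the Lewis acid EtAlCl2 A3, in which its E-configured 2-methyl enoate C4=C5 adds across the diene C10=C1–C2=C3, giving the trans-fused Δ1-octalin A1 with a C6 silyl ether, a C8 ketal and a PMB-oxyethyl arm on C9.
- For: one step sets C4, C5 and C10, and O6 and the C9 carbon substituent are in place from the start. On these two points it is stronger than the chosen route, which needs a remote C–H oxidation and a cross-coupling.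
- Against: the diene terminus C10 is 1,1-disubstituted, so one substituent must sit inside the s-cis diene. The dienophile is trisubstituted and β-branched, and two quaternary carbons form in one transition state. Endo/exo and facial selectivity must come from two stereocentres in a flexible tether. A2 itself needs two separately made stereocentres and two defined trisubstituted alkenes, and A1 still needs hydrogenation, methylenation at C8 and the whole side chain.
- Comparison: the stereotriad is the uncertain part of this route, whereas the chosen route takes it from the pool with no selectivity question and pays with a late C6 oxidation.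

**Alternative 2:** The decalin is cut at C4–C5 and C9–C10. In the forward step MeAlCl2 A6 opens the C3–C4 epoxide of the acyclic epoxy β-keto ester A5, C5 of the alkene attacks C4 and the enol carbon C9 traps the C10 cation, giving A4, a 3-hydroxy-8-oxo trans-decalin with the C11 ester on C9 and silyl-protected C18.
- For: both rings and C4, C5, C9 and C10 form in one step, and either enantiomeric series is available through the epoxide. Ring B emerges with a C8 ketone and C11 already on C9, so the exocyclic methylene is one olefination away. That is clearly more direct than the triflate coupling and allylic transposition used here.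
- Against: the C3 hydroxyl is not in the target and must be removed. C6 has no oxygen and no nearby handle, so a C18-directed C–H oxidation is still needed. The oxygenated carbon on the epoxide terminus destabilises the developing cation, which usually costs efficiency in such bicyclisations. The enantiomeric purity is only that of the epoxide.
- Comparison: the route is of similar length; it gains a better ring B but loses the secure C4/C5/C10 and adds a deoxygenation, so there is no net gain.

**Alternative 3:** Ring A is cut at C1–C10. In the forward step Fe(acac)3 A9 and PhSiH3 A10 transfer a hydrogen atom to C20 of the exocyclic alkene of the ring B precursor A8, and the tertiary C10 radical adds to C1 of the vinyl ketone, giving the 3-oxo trans-decalin A7 with a C6 silyl ether, a C9 ketal and a C18 methyl ester.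
- For: the conditions are mild, the C10 quaternary centre and the C20 methyl arise together, and O6 is present from the start (stronger than the chosen route on that point).
- Against: the step makes one bond and one stereocentre. C4, C5 and C6, including quaternary C4 next to two stereocentres, must already be in A8, so the hard part is moved and not solved. The ring fusion depends on the conformation of a radical. The C3 ketone must then be removed next to quaternary C4, and the C9 ketal must be turned into the C9–C11 bond and the C8 methylene.
- Comparison: the chosen route gets C4, C5 and C10 at no cost and closes ring B with useful functionality in one condensation, but it is weaker at C6.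

Key step: step 5

**Remarks on the chemistry.** Every intermediate carries the labdane numbering of the target (C17 on C8, C18 and C19 on C4, C20 on C10), also where this differs from abietane numbering. Compound 1 is taken as the commercial, enantiopure (+)-acid. C8 of 10–12 is epimerisable (β-keto ester, partly enolised) and is written without a descriptor.

## Route

**Step 1**
Reactants: 1 dehydroabietic acid; 2 (trimethylsilyl)diazomethane
Product: 3 methyl dehydroabietate
Conditions: TMSCHN2 (2 M in hexanes), toluene/MeOH 4:1, 0 °C to rt
Reagents that add atoms: (trimethylsilyl)diazomethane (2), C[Si](C)(C)C=[N+]=[N-]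
Why: O-methylation of the carboxylate by the protonated diazoalkane is insensitive to the hindrance of the neopentyl acid; this ester marks the carbon that will be C9.

**Step 2**
Reactants: 3 methyl dehydroabietate
Product: 4 seco diacid, 2-(2-carboxyethyl)-3-(methoxycarbonyl)-1,3-dimethylcyclohexane-1-carboxylic acid
Conditions: RuCl3·3H2O (5 mol%), NaIO4 (18 equiv), CCl4/MeCN/H2O 2:2:3, rt
Reagents that add atoms: sodium periodate, [Na+].[O-]I(=O)(=O)=O; water, O
Why: Oxidative degradation of the trialkylbenzene ring by catalytic RuO4 leaves the two ring-fusion arene carbons as carboxyl groups (C18 on C4, side-chain acid on C7) and burns off the rest. No stereocentre is touched, and the molecule is now chiral only because C9 is an ester and C18 an acid.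

**Step 3**
Reactants: 4 seco diacid; 2 (trimethylsilyl)diazomethane
Product: 7 diazoketone acid, 2-(4-diazo-3-oxobutyl)-3-(methoxycarbonyl)-1,3-dimethylcyclohexane-1-carboxylic acid, via bis(acid chloride) 5 (not isolated), via diazoketone acid chloride 6 (not isolated)
Conditions: (COCl)2, DMF (cat.), CH2Cl2, 0 °C to rt; evaporate; TMSCHN2 (2.2 equiv), THF/MeCN 1:1, 0 °C; evaporate; aq. NaHCO3, DMAP (cat.), THF, rt
Reagents that add atoms: (trimethylsilyl)diazomethane (2), C[Si](C)(C)C=[N+]=[N-]; water, O
Why: First stage of the Arndt–Eistert homologation: only the unhindered primary acyl chloride acylates the bulky, weakly nucleophilic diazoalkane at 0 °C. The neopentyl C18 acyl chloride does not react and is hydrolysed back to the acid on bicarbonate work-up.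

**Step 4**
Reactants: 7 diazoketone acid
Product: 9 seco diester acid, 3-(methoxycarbonyl)-2-(4-methoxy-4-oxobutyl)-1,3-dimethylcyclohexane-1-carboxylic acid, via ketene 8 (not isolated)
Conditions: PhCO2Ag (10 mol%), Et3N, MeOH, rt to 50 °C, dark
Reagents that add atoms: methanol, CO
Why: Wolff rearrangement: the C7 methylene migrates to the carbene carbon (new C8) and methanol traps the ketene, while the C18 carboxylate is a spectator. Acid 9 is taken out by bicarbonate extraction, which also removes any neutral C18 ester (an achiral triester).

**Step 5**
Reactants: 9 seco diester acid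
Product: 10 β-keto ester acid, trans-fused 6-(methoxycarbonyl)-1,4a-dimethyl-5-oxodecahydronaphthalene-1-carboxylic acid (9-oxo, CO2Me on C8, C18 acid)
Conditions: KOtBu (3.5 equiv), THF, 0 °C to 50 °C; cold 1 M HCl to pH 3
Reagents that add atoms: none
Why: Dieckmann condensation: the first equivalent of base makes the C18 carboxylate, the second enolises the side-chain ester at C8, and the enolate adds to the C9 ester carbonyl on C10, closing ring B in a 6-exo-trig (enolexo) mode with loss of methoxide. The third equivalent deprotonates the new β-keto ester at C8 and pulls the equilibrium over. The closest known reaction type is the Dieckmann cyclisation onto a neopentyl, α,α-disubstituted ester, which has no α-hydrogen, so only one enolate can form. Ring B can only close trans, because C5 and C10 are already stereocentres and the chain on C5 and the ester on C10 are vicinal and both equatorial on the ring A chair that has the two methyls axial. The one new stereocentre, C8, lies between two carbonyls, is formed as the enolate and is erased in step 7, so nothing has to be controlled there. The selectivity that matters is between the 1,3-related carboxyl carbons C9 and C18: C18 is a carboxylate and not an electrophile, while C9 is the methyl ester carried from 1. Closure on C18 would give the mirror-image skeleton, so this distinction, not a new stereocentre, carries the absolute configuration.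

**Step 6**
Reactants: 10 β-keto ester acid
Product: 12 keto ester amide (C18 primary amide), via acid chloride 11 (not isolated)
Conditions: (COCl)2, DMF (cat.), CH2Cl2, 0 °C; evaporate; NH3 (0.5 M in 1,4-dioxane), THF, 0 °C, 20 min; dilute HCl wash
Reagents that add atoms: ammonia, N
Why: Aminolysis of the acyl chloride is fast even at the hindered C18. The β-keto ester only forms its ammonium enolate during the short cold exposure and is restored by the acid wash.

**Step 7**
Reactants: 12 keto ester amide
Product: 13 enol triflate amide (C8=C9, triflate on C9, CO2Me on C8, C18 amide)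
Conditions: NaH (1.1 equiv), THF, 0 °C; N-(5-chloropyridin-2-yl)triflimide (1.2 equiv), 0 °C to rt; aq. NH4Cl
Reagents that add atoms: N-(5-chloropyridin-2-yl)bis(trifluoromethanesulfonimide), O=S(=O)(N(c1ccc(Cl)cn1)S(=O)(=O)C(F)(F)F)C(F)(F)F
Why: One equivalent of base deprotonates only the β-keto ester, and O-sulfonylation of the enolate gives the β-triflyloxy enoate. A triflimide is used because triflic anhydride would dehydrate the primary amide.

**Step 8**
Reactants: 13 enol triflate amide
Product: 16 lactone enol triflate (18,6-olide, O6 equatorial and cis to H5), via N-iodoamide 14 (not isolated), via iminolactone 15 (not isolated)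
Conditions: PhI(OAc)2 (2.5 equiv), I2 (1.2 equiv), ClCH2CH2Cl, hν (tungsten lamp), 50 °C; aq. Na2S2O3; AcOH/THF/H2O, rt
Reagents that add atoms: water, O
Why: Hofmann–Löffler–Freytag-type N-iodoamide photolysis: the amidyl radical takes the equatorial hydrogen of C6 through a six-membered transition state (the only δ-hydrogen in reach, since equatorial C18 is anti to C2); C6 is iodinated and captured by the amide oxygen, and mild aqueous acid hydrolyses the iminolactone. The new C6–O bond can only be equatorial, because equatorial C18 and equatorial O6 are peri-related while an axial C6–O cannot be spanned by a five-membered ring; this is the configuration of the target.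

**Step 9**
Reactants: 16 lactone enol triflate; 17 allyltributylstannane
Product: 18 allyl lactone ester (allyl on C9, C8=C9, CO2Me on C8, 18,6-olide)
Conditions: Pd(PPh3)4 (5 mol%), LiCl (3 equiv), THF, 65 °C
Reagents that add atoms: allyltributylstannane (17), C=CC[Sn](CCCC)(CCCC)CCCC
Why: Stille coupling: the electron-poor C9 triflate adds to zerovalent palladium, chloride replaces triflate, the allyl group is transferred from tin and reductive elimination forms C9–C11. The lactone and ester are inert.

**Step 10**
Reactants: 18 allyl lactone ester
Product: 19 triol (C17 allylic alcohol on C8, C6 hydroxyl, C18 hydroxyl, C8=C9, allyl on C9)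
Conditions: LiAlH4 (4 equiv), THF, 0 °C to rt; H2O, aq. NaOH work-up
Reagents that add atoms: none
Why: Hydride reduces the lactone to the 6,18-diol by acyl–oxygen cleavage (C6 keeps its configuration). The ester on the tetrasubstituted alkene is reduced 1,2 to the allylic alcohol.

**Step 11**
Reactants: 19 triol
Product: 22 allyl diol (C8=C17 exocyclic methylene, H on C9 anti to C20, C6 and C18 hydroxyls), via allylic sulfonylhydrazide 20 (not isolated), via allylic diazene 21 (not isolated)
Conditions: PPh3, DEAD, 2-nitrobenzenesulfonylhydrazide (1.5 equiv each), N-methylmorpholine, −30 °C; then rt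
Reagents that add atoms: none
Why: Reductive allylic transposition: Mitsunobu displacement occurs only at the primary allylic C17 (C18 is neopentyl, C6 hindered secondary); loss of sulfinate gives the monoalkyl diazene, which transfers its hydrogen to C9 in a retro-ene reaction with loss of dinitrogen. Hydrogen is delivered axially on the face anti to the adjacent axial C20 methyl, which puts C11 equatorial as in the target.

**Step 12**
Reactants: 22 allyl diol; 23 methacrolein
Product: 24 enal diol (C12=C13 E, aldehyde C14)
Conditions: second-generation Hoveyda–Grubbs catalyst (5 mol%), methacrolein (10 equiv), CH2Cl2, 40 °C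
Reagents that add atoms: methacrolein (23), CC(=C)C=O
Why: Olefin cross-metathesis of the unhindered terminal alkene with a 1,1-disubstituted enal gives the conjugated trisubstituted enal with the E geometry under thermodynamic control. The hindered 1,1-disubstituted C8=C17 alkene does not take part and free hydroxyls are tolerated.

**Step 13**
Reactants: 24 enal diol; 25 methyltriphenylphosphonium bromide
Product: 26 diene diol
Conditions: Ph3PCH3Br (4 equiv), KOtBu (3.8 equiv), THF, 0 °C; then 24, 0 °C to rt
Reagents that add atoms: methyltriphenylphosphonium bromide (25), C[P+](c1ccccc1)(c1ccccc1)c1ccccc1.[Br-]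
Why: Wittig methylenation of the enal occurs by 1,2-addition and leaves the C12=C13 geometry untouched; the excess ylide covers the two hydroxyls.

**Step 14**
Reactants: 26 diene diol
Product: 27 C18 silyl ether (C6 hydroxyl free)
Conditions: TBSCl (1.2 equiv), imidazole, CH2Cl2, 0 °C
Reagents that add atoms: tert-butyldimethylsilyl chloride, CC(C)(C)[Si](C)(C)Cl
Why: Silylation is selective for the primary hydroxyl over the secondary C6 hydroxyl, which is flanked by C5 and peri to the C4 substituents.

**Step 15**
Reactants: 27 C18 silyl ether
Product: 28 C6 acetate C18 silyl ether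
Conditions: Ac2O (3 equiv), DMAP (0.3 equiv), Et3N, CH2Cl2, rt
Reagents that add atoms: acetic anhydride, CC(=O)OC(C)=O
Why: DMAP-catalysed acylation of the remaining hindered secondary alcohol; O6 is acetylated while C18 cannot yet act as an acyl donor, so no lactone can form.

**Step 16**
Reactants: 28 C6 acetate C18 silyl ether
Product: 29 acetoxy alcohol (C6 acetate, C18 hydroxyl)
Conditions: HF·pyridine, pyridine, THF, 0 °C to rt; NaHCO3 quench
Reagents that add atoms: none
Why: Buffered fluoride cleaves the primary silyl ether without base, which avoids acetyl migration from O6 to O18, and leaves the diene and exocyclic alkene alone. The product is oxidised without storage.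

**Step 17**
Reactants: 29 acetoxy alcohol
Product: 30 acetoxy aldehyde (C18 aldehyde)
Conditions: Dess–Martin periodinane, NaHCO3, CH2Cl2, 0 °C to rt
Reagents that add atoms: none
Why: Dess–Martin oxidation of the neopentyl primary alcohol is neutral and spares the alkenes; the aldehyde has no α-hydrogen and cannot epimerise.

**Step 18**
Reactants: 30 acetoxy aldehyde
Product: 31 target, (1S,4aS,5R,8R,8aS)-8-acetoxy-1,4a-dimethyl-6-methylidene-5-[(2E)-3-methylpenta-2,4-dien-1-yl]decahydronaphthalene-1-carboxylic acid
Conditions: NaClO2, NaH2PO4, 2-methyl-2-butene (excess), t-BuOH/H2O, 0 °C to rt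
Reagents that add atoms: sodium chlorite, [Na+].[O-]Cl=O
Why: Pinnick oxidation converts the hindered aldehyde to the acid; the scavenger alkene takes up the hypochlorite, which protects the diene and the exocyclic alkene, and the acetate is stable at this pH.

## Compound list

1 | dehydroabietic acid, (+)-abieta-8,11,13-trien-18-oic acid | CC(C)c1ccc2c(c1)CC[C@H]3[C@@](C(=O)O)(C)CCC[C@]23C | starting material
2 | (trimethylsilyl)diazomethane | C[Si](C)(C)C=[N+]=[N-] | starting material
3 | methyl dehydroabietate | CC(C)c1ccc2c(c1)CC[C@H]3[C@@](C(=O)OC)(C)CCC[C@]23C | intermediate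
4 | seco diacid, 2-(2-carboxyethyl)-3-(methoxycarbonyl)-1,3-dimethylcyclohexane-1-carboxylic acid (methyls cis, ring carboxyl carbons cis, chain cis to the methyls; ester = C9, ring acid = C18) | OC(=O)CC[C@H]1[C@@](C(=O)OC)(C)CCC[C@]1(C)C(=O)O | intermediate
5 | bis(acid chloride) of 4 | ClC(=O)CC[C@H]1[C@@](C(=O)OC)(C)CCC[C@]1(C)C(Cl)=O | intermediate (not isolated)
6 | diazoketone acid chloride, methyl 3-(chlorocarbonyl)-2-(4-diazo-3-oxobutyl)-1,3-dimethylcyclohexane-1-carboxylate | [N-]=[N+]=CC(=O)CC[C@H]1[C@@](C(=O)OC)(C)CCC[C@]1(C)C(Cl)=O | intermediate (not isolated)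
7 | diazoketone acid, 2-(4-diazo-3-oxobutyl)-3-(methoxycarbonyl)-1,3-dimethylcyclohexane-1-carboxylic acid | [N-]=[N+]=CC(=O)CC[C@H]1[C@@](C(=O)OC)(C)CCC[C@]1(C)C(=O)O | intermediate
8 | ketene, 3-(methoxycarbonyl)-1,3-dimethyl-2-(4-oxobut-3-en-1-yl)cyclohexane-1-carboxylic acid | O=C=CCC[C@H]1[C@@](C(=O)OC)(C)CCC[C@]1(C)C(=O)O | intermediate (not isolated)
9 | seco diester acid, 3-(methoxycarbonyl)-2-(4-methoxy-4-oxobutyl)-1,3-dimethylcyclohexane-1-carboxylic acid | COC(=O)CCC[C@H]1[C@@](C(=O)OC)(C)CCC[C@]1(C)C(=O)O | intermediate
10 | β-keto ester acid, trans-fused 6-(methoxycarbonyl)-1,4a-dimethyl-5-oxodecahydronaphthalene-1-carboxylic acid (9-oxo, 8-CO2Me, 18-acid) | O=C1C(C(=O)OC)CC[C@H]2[C@@]1(C)CCC[C@]2(C)C(=O)O | intermediate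
11 | C18 acid chloride of 10 | O=C1C(C(=O)OC)CC[C@H]2[C@@]1(C)CCC[C@]2(C)C(Cl)=O | intermediate (not isolated)
12 | keto ester amide, methyl 5-carbamoyl-5,8a-dimethyl-1-oxodecahydronaphthalene-2-carboxylate (trans-fused) | O=C1C(C(=O)OC)CC[C@H]2[C@@]1(C)CCC[C@]2(C)C(N)=O | intermediate
13 | enol triflate amide (C8=C9, 9-triflyloxy, 8-CO2Me, 18-amide) | FC(F)(F)S(=O)(=O)OC1=C(C(=O)OC)CC[C@H]2[C@@]1(C)CCC[C@]2(C)C(N)=O | intermediate
14 | N-iodoamide of 13 | FC(F)(F)S(=O)(=O)OC1=C(C(=O)OC)CC[C@H]2[C@@]1(C)CCC[C@]2(C)C(=O)NI | intermediate (not isolated)
15 | iminolactone (cyclic imidate C18(=NH)–O–C6) | FC(F)(F)S(=O)(=O)OC1=C(C(=O)OC)C[C@@H]3[C@H]2[C@@]1(C)CCC[C@]2(C)C(=N)O3 | intermediate (not isolated)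
16 | lactone enol triflate (18,6-olide; O6 equatorial, cis to H5) | FC(F)(F)S(=O)(=O)OC1=C(C(=O)OC)C[C@@H]3[C@H]2[C@@]1(C)CCC[C@]2(C)C(=O)O3 | intermediate
17 | allyltributylstannane | C=CC[Sn](CCCC)(CCCC)CCCC | starting material
18 | allyl lactone ester (9-allyl, C8=C9, 8-CO2Me, 18,6-olide) | C=CCC1=C(C(=O)OC)C[C@@H]3[C@H]2[C@@]1(C)CCC[C@]2(C)C(=O)O3 | intermediate
19 | triol (9-allyl, C8=C9, 17-ol, 6-ol, 18-ol) | C=CCC1=C(CO)C[C@@H](O)[C@H]2[C@@]1(C)CCC[C@]2(C)CO | intermediate
20 | allylic sulfonylhydrazide, N-(C17)-N-(2-nitrobenzenesulfonyl)hydrazine of 19 | C=CCC1=C(CN(N)S(=O)(=O)c3ccccc3[N+](=O)[O-])C[C@@H](O)[C@H]2[C@@]1(C)CCC[C@]2(C)CO | intermediate (not isolated)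
21 | allylic diazene (C17–N=NH) | C=CCC1=C(CN=N)C[C@@H](O)[C@H]2[C@@]1(C)CCC[C@]2(C)CO | intermediate (not isolated)
22 | allyl diol (8(17)-methylene, 9-H anti to C20, 9-allyl, 6-ol, 18-ol) | C=CC[C@@H]1C(=C)C[C@@H](O)[C@H]2[C@@]1(C)CCC[C@]2(C)CO | intermediate
23 | methacrolein | CC(=C)C=O | starting material
24 | enal diol (12E-en-14-al, 8(17)-methylene, 6-ol, 18-ol) | O=C/C(C)=C/C[C@@H]1C(=C)C[C@@H](O)[C@H]2[C@@]1(C)CCC[C@]2(C)CO | intermediate
25 | methyltriphenylphosphonium bromide | C[P+](c1ccccc1)(c1ccccc1)c1ccccc1.[Br-] | starting material
26 | diene diol, ent-labda-8(17),12E,14-triene-6,18-diol with the target configuration | C=C/C(C)=C/C[C@@H]1C(=C)C[C@@H](O)[C@H]2[C@@]1(C)CCC[C@]2(C)CO | intermediate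
27 | C18 tert-butyldimethylsilyl ether of 26 | C=C/C(C)=C/C[C@@H]1C(=C)C[C@@H](O)[C@H]2[C@@]1(C)CCC[C@]2(C)CO[Si](C)(C)C(C)(C)C | intermediate
28 | C6 acetate C18 silyl ether | C=C/C(C)=C/C[C@@H]1C(=C)C[C@@H](OC(C)=O)[C@H]2[C@@]1(C)CCC[C@]2(C)CO[Si](C)(C)C(C)(C)C | intermediate
29 | acetoxy alcohol (6-acetoxy, 18-ol) | C=C/C(C)=C/C[C@@H]1C(=C)C[C@@H](OC(C)=O)[C@H]2[C@@]1(C)CCC[C@]2(C)CO | intermediate
30 | acetoxy aldehyde (6-acetoxy, 18-al) | C=C/C(C)=C/C[C@@H]1C(=C)C[C@@H](OC(C)=O)[C@H]2[C@@]1(C)CCC[C@]2(C)C=O | intermediate
31 | (1S,4aS,5R,8R,8aS)-8-acetoxy-1,4a-dimethyl-6-methylidene-5-[(2E)-3-methylpenta-2,4-dien-1-yl]decahydronaphthalene-1-carboxylic acid | C=C/C(C)=C/C[C@@H]1C(=C)C[C@@H](OC(C)=O)[C@H]2[C@@]1(C)CCC[C@]2(C)C(=O)O | target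

## Step count and least certain steps

Total: 18 steps. Longest linear sequence: 18 steps from 1; compounds 2, 17, 23 and 25 are bought.

**Step 5 (key step).** Ring closure may be slow because the C9 carbonyl is neopentyl and shielded by an axial methyl, so intermolecular Claisen condensation or ester cleavage can compete. More serious is transfer of the methyl ester from C9 to C18 by attack of the carboxylate in the ring-flipped chair, where the carboxyls are 1,3-diaxial; this would erode enantiomeric purity, since closure on C18 gives the mirror-image skeleton. The fallback sets out from 9 and tells the two carboxyls apart by size instead of charge, under irreversible enolisation. O-tert-butylation of the acid with tert-butyl 2,2,2-trichloroacetimidate and catalytic BF3·OEt2 gives the C18 tert-butyl ester F1, a triester. LiN(SiMe3)2 in THF, from −78 °C to rt, closes the chain enolate onto the methyl ester carbon C9 and gives the tert-butyl keto ester F2, from which CF3CO2H in CH2Cl2 removes the tert-butyl group, and the route is rejoined at 10.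

**Step 8.** The C6 radical or cation may escape capture by the amide oxygen and lose a proton toward C7 (conjugation with C8=C9). The trivalent iodine oxidant may also trigger a Hofmann-type shift of C4 to nitrogen, or closure may occur through nitrogen to a lactam. The fallback sets out from 10 and uses an alkoxy radical in place of the amidyl radical. NaH, 2.2 equiv, and N-(5-chloropyridin-2-yl)triflimide give the enol triflate acid F3, and BH3·SMe2 reduces only its free acid to give the enol triflate alcohol F4, in which C18 is a primary alcohol. The hypoiodite reaction with PhI(OAc)2 and I2 under irradiation abstracts the same C6 hydrogen and closes the 6,18-epoxide F5, a tetrahydrofuran. CrO3 in AcOH, the classical oxidation of such cyclic ethers to lactones, then converts the ether methylene C18 to the carbonyl, which returns to 16.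

**Step 2.** Oxidation at the benzylic methylene (C7) may run ahead of ring degradation; the resulting aryl ketone deactivates the arene, and further degradation shortens the side chain by one carbon. The fallback sets out from 3 and makes the ring electron-rich first. Friedel–Crafts acetylation with AcCl and AlCl3 gives methyl 12-acetyldehydroabietate F6, Baeyer–Villiger oxidation with mCPBA gives methyl 12-acetoxydehydroabietate F7, and K2CO3 in MeOH gives the phenol methyl 12-hydroxydehydroabietate F8, whose ring is cleaved by ozone in CH2Cl2/MeOH at −78 °C with H2O2/HCO2H work-up, returning to 4.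

**Step 3.** Both acyl chlorides may react with the diazoalkane, or hydrolysis of the C18 acyl chloride may be incomplete, so that C18 is esterified in step 4 and material is lost as the achiral triester. The C18 acyl chloride may also close onto the cis-1,3 ester to a cyclic anhydride, which would cost the distinction between C9 and C18. The fallback sets out from 4 and protects C18 explicitly, so that C18 never becomes an acyl chloride. BnBr and K2CO3 in DMF give the dibenzyl ester F9, and LiOH in THF/H2O at 0 °C saponifies only the unhindered side-chain ester to give the C18 benzyl ester acid F10, which (COCl)2 and then TMSCHN2 convert to the C18 benzyl ester diazoketone F11, and PhCO2Ag/Et3N in MeOH then gives the homologated C18 benzyl ester F12 of the seco diester acid; H2 over 10% Pd/C returns to 9.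

**Step 9.** Allyl transfer to the hindered C9 may be slow, and palladium hydride may move the allyl double bond into conjugation; the later cross-metathesis (step 12) depends on an intact terminal alkene. The fallback sets out from 16 and brings C11–C12 as a masked aldehyde. Negishi coupling with (1,3-dioxolan-2-ylmethyl)zinc bromide, catalysed by Pd(dppf)Cl2 in THF at 60 °C, gives the dioxolanylmethyl lactone ester F13, LiAlH4 gives the acetal triol F14, and the reductive transposition of step 11 gives the acetal diol F15, from which pyridinium tosylate in wet acetone frees the C12 aldehyde diol F16, and a Wittig reaction with 2-(triphenylphosphoranylidene)propanal in toluene at 90 °C gives the E-enal and returns to 24, bypassing steps 9 to 12.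

**Step 11.** Hydrogen delivery to C9 may show poor facial selectivity, or the Mitsunobu reagents may cause ether formation between O6 and C18. The fallback sets out from 19 and uses palladium hydride in place of the diazene. ClCO2Me, pyridine and DMAP give the tris(methyl carbonate) F17, and Pd(OAc)2/n-Bu3P with HCO2H/Et3N in THF ionises only its allylic carbonate; palladium sits on the face anti to C20 and passes hydride to C9 from that face, giving the transposed bis(methyl carbonate) F18, whose two remaining carbonates are cleaved by K2CO3 in MeOH, returning to 22.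

## Further compounds

F1 | step 5 | C18 tert-butyl ester of 9, 1-tert-butyl 3-methyl 2-(4-methoxy-4-oxobutyl)-1,3-dimethylcyclohexane-1,3-dicarboxylate | COC(=O)CCC[C@H]1[C@@](C(=O)OC)(C)CCC[C@]1(C)C(=O)OC(C)(C)C
F2 | step 5 | tert-butyl ester of β-keto ester acid 10 | O=C1C(C(=O)OC)CC[C@H]2[C@@]1(C)CCC[C@]2(C)C(=O)OC(C)(C)C
F3 | step 8 | enol triflate acid (9-triflyloxy, C8=C9, 18-acid) | FC(F)(F)S(=O)(=O)OC1=C(C(=O)OC)CC[C@H]2[C@@]1(C)CCC[C@]2(C)C(=O)O
F4 | step 8 | enol triflate C18 alcohol | FC(F)(F)S(=O)(=O)OC1=C(C(=O)OC)CC[C@H]2[C@@]1(C)CCC[C@]2(C)CO
F5 | step 8 | 6,18-epoxide (tetrahydrofuran) enol triflate | FC(F)(F)S(=O)(=O)OC1=C(C(=O)OC)C[C@@H]3[C@H]2[C@@]1(C)CCC[C@]2(C)CO3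
F6 | step 2 | methyl 12-acetyldehydroabietate | CC(C)c1c(C(C)=O)cc2c(c1)CC[C@H]3[C@@](C(=O)OC)(C)CCC[C@]23C
F7 | step 2 | methyl 12-acetoxydehydroabietate | CC(C)c1c(OC(C)=O)cc2c(c1)CC[C@H]3[C@@](C(=O)OC)(C)CCC[C@]23C
F8 | step 2 | methyl 12-hydroxydehydroabietate | CC(C)c1c(O)cc2c(c1)CC[C@H]3[C@@](C(=O)OC)(C)CCC[C@]23C
F9 | step 3 | dibenzyl ester of 4 | O=C(OCc2ccccc2)CC[C@H]1[C@@](C(=O)OC)(C)CCC[C@]1(C)C(=O)OCc3ccccc3
F10 | step 3 | C18 benzyl ester acid | OC(=O)CC[C@H]1[C@@](C(=O)OC)(C)CCC[C@]1(C)C(=O)OCc2ccccc2
F11 | step 3 | C18 benzyl ester diazoketone | [N-]=[N+]=CC(=O)CC[C@H]1[C@@](C(=O)OC)(C)CCC[C@]1(C)C(=O)OCc2ccccc2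
F12 | step 3 | C18 benzyl ester of 9 | COC(=O)CCC[C@H]1[C@@](C(=O)OC)(C)CCC[C@]1(C)C(=O)OCc2ccccc2
F13 | step 9 | dioxolanylmethyl lactone ester (9-(1,3-dioxolan-2-ylmethyl), C8=C9, 8-CO2Me, 18,6-olide) | C1(OCCO1)CC2=C(C(=O)OC)C[C@@H]4[C@H]3[C@@]2(C)CCC[C@]3(C)C(=O)O4
F14 | step 9 | acetal triol | C1(OCCO1)CC2=C(CO)C[C@@H](O)[C@H]3[C@@]2(C)CCC[C@]3(C)CO
F15 | step 9 | acetal diol (8(17)-methylene, 9-H anti to C20) | C1(OCCO1)C[C@@H]2C(=C)C[C@@H](O)[C@H]3[C@@]2(C)CCC[C@]3(C)CO
F16 | step 9 | C12 aldehyde diol | O=CC[C@@H]1C(=C)C[C@@H](O)[C@H]2[C@@]1(C)CCC[C@]2(C)CO
F17 | step 11 | tris(methyl carbonate) of 19 | C=CCC1=C(COC(=O)OC)C[C@@H](OC(=O)OC)[C@H]2[C@@]1(C)CCC[C@]2(C)COC(=O)OC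
F18 | step 11 | bis(methyl carbonate) of 22 | C=CC[C@@H]1C(=C)C[C@@H](OC(=O)OC)[C@H]2[C@@]1(C)CCC[C@]2(C)COC(=O)OC
A1 | alternative 1 | trans-fused Δ1-octalin methyl ester with C6 silyl ether, C8 ketal and PMB-oxyethyl on C9 | COc1ccc(COCC[C@@H]2C3(OCCO3)C[C@@H](O[Si](C)(C)C(C)(C)C)[C@H]4[C@@]2(C)C=CC[C@]4(C)C(=O)OC)cc1
A2 | alternative 1 | acyclic tetraene (E-2-methyl enoate, E-diene, C6 silyl ether, C8 ketal, PMB-oxyethyl on C9) | COc1ccc(COCC[C@@H](/C(C)=C/C=C)C2(OCCO2)C[C@@H](O[Si](C)(C)C(C)(C)C)/C=C(\C)C(=O)OC)cc1
A3 | alternative 1 | ethylaluminium dichloride | CC[Al](Cl)Cl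
A4 | alternative 2 | 3-hydroxy-8-oxo trans-decalin with C11 ester on C9 and C18 silyl ether | COC(=O)[C@@H]1C(=O)CC[C@H]2[C@@]1(C)CC[C@@H](O)[C@]2(C)CO[Si](c3ccccc3)(c3ccccc3)C(C)(C)C
A5 | alternative 2 | acyclic epoxy β-keto ester (E-alkene, C3–C4 epoxide, C18 silyl ether) | COC(=O)CC(=O)CC/C=C(\C)CC[C@H]1O[C@]1(C)CO[Si](c2ccccc2)(c2ccccc2)C(C)(C)C
A6 | alternative 2 | methylaluminium dichloride | C[Al](Cl)Cl
A7 | alternative 3 | 3-oxo trans-decalin methyl ester with C6 silyl ether and C9 ketal | O1CCOC12CC[C@@H](O[Si](C)(C)C(C)(C)C)[C@H]3[C@@]2(C)CCC(=O)[C@]3(C)C(=O)OC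
A8 | alternative 3 | ring B precursor (exocyclic C10=C20 alkene, C9 ketal, C6 silyl ether, vinyl ketone and ester on C4) | C=CC(=O)[C@](C)(C(=O)OC)[C@H]1[C@H](O[Si](C)(C)C(C)(C)C)CCC2(OCCO2)C1=C
A9 | alternative 3 | iron tris(acetylacetonate), Fe(acac)3 | CC(=O)/C=C(/C)[O-].CC(=O)/C=C(/C)[O-].CC(=O)/C=C(/C)[O-].[Fe+3]
A10 | alternative 3 | phenylsilane | [SiH3]c1ccccc1
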